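The readings stem from a simulated flask on assumed constants; noise was put on by code.

A charge of solid reagent smaller than either earlier one, 2.00 equiv, was what I had to predict for this flask.

| flask | substrate | solid reagent | remark | time |
|---|---|---|---|---|
| ochre | 0.25 M | 2.8 equiv | run made earlier |  |
| red | 0.25 M | 4.4 equiv | run made earlier |  |
| flask | 0.25 M | 2.00 equiv |  | 50 min |

| run | time / min | target / % | substrate / % |
|---|---|---|---|
| ochre | 5.00 | 1.1 | 96.0 |
| ochre | 8.00 | 3.0 | 93.3 |
| ochre | 12.0 | 7.7 | 88.8 |
| ochre | 20.0 | 17.7 | 78.2 |
| ochre | 40.0 | 38.2 | 53.3 |
| ochre | 60.0 | 55.4 | 34.3 |
| red | 5.00 | 2.8 | 95.2 |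
| red | 8.00 | 4.5 | 92.8 |
| red | 12.0 | 7.0 | 87.9 |
| red | 20.0 | 17.4 | 78.3 |
| red | 40.0 | 37.9 | 53.1 |
| red | 60.0 | 55.5 | 34.7 |

(scatter of a reading: 0.5 percentage points)

- as a solid, counted per litre of solution: solid reagent
- at the start none of the solid reagent is in solution

- north: doubling the dissolution coefficient of the solid reagent, all else as stated
- north-east: doubling the solubility of the solid reagent, all else as stated

1. amount of target at 50 min, in percent of the substrate charged
2. the change that raises the amount of target at 50 min, in percent of the substrate charged most ("none" if none brings more than 2 percentage points) (north / north-east / none)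
3. amount of target at 50 min, in percent of the substrate charged, after north

I turned the solid charge first. The ochre and red runs, with 2.8 equiv and 4.4 equiv, read 55.4% and 55.5% target at 60.0 min, so I expected no change beyond the scatter from the cut. Time came next: midway between the mean readings at 40.0 min and 60.0 min, I put target in this flask at 46.8%.

The two physical settings needed a quantity. I treated substrate's fall as pseudo-first-order and took the minutes it needs to fall by a factor e from the mean readings: 51.8 min early, then 46.2 min. A straight line through these gives a fixed 34.8 min plus 25.9 min times the substrate fraction. I read the part that scales with substrate as the crawl of dissolving. At the 42.8% substrate I expected at 50 min, the drag share, that part divided by the whole time, is 24.1% by my estimate. On this reading, doubling the dissolution coefficient divides that part by 2, taking the time from 45.9 min to 40.4 min. Doubling solubility, on the same reading, divides the whole by 2, to 23.0 min, which is shorter, so I chose north-east.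

The forecast said 47%, north-east, and 55% after north, judging that “the reaction is mostly solubility-limited and only partly dissolution-limited”.

The flask gave 47.5% target, and 56.5% after north. The best change was north-east, worth 17 percentage points against 9 points.

    substrate ⇌ tight pair (K = 0.0180, k = 0.00170 s⁻¹)
    tight pair ⇌ loose pair (K = 0.380, k = 0.220 s⁻¹)
    partner + tight pair → target (k = 0.150 L mol⁻¹ s⁻¹)
    partner + loose pair → isomer of the product (k = 0.0770 L mol⁻¹ s⁻¹)
    solid reagent ⇌ partner, rate k5*(cs5 - [partner]) while solid is left; crystals form when [partner] > cs5 (solubility = 0.230 M, k = 8.10 × 10⁻⁴ s⁻¹)

At 50.0 min in this flask, partner, the solid reagent once dissolved, was being made 1.46 times faster than it was used up, each step taken net. It stood 32.4% short of saturation, against my drag share of 24.1%. In the same flask read at 120 min, substrate at 6.79% gives a drag share of 4.80%. There partner stood 8.48% short of saturation, and target reached 78.1%.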